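## Structural features

- The target is a bicyclo[3.3.1]nonane-2,4,9-trione. Ring A (C1–C2–C3–C4–C5–C9) holds the enolized 2,4-diketone with the 3,4-dihydroxybenzoyl group on C3. Ring B (C1–C9–C5–C6–C7–C8) holds the gem-dimethyl carbon C8 and the prenylated C7. The rings share C1, C9 and C5.
- C1 and C5 are quaternary bridgeheads, each with a prenyl group. C7 is tertiary with its prenyl group exo: equatorial on a chair ring B, cis to the bridgehead prenyl groups, anti to ring A. The configuration is (1S,5S,7R).
- C1 is bonded to the quaternary C8, so the C1–C8 bond joins two fully substituted carbons. This bond, together with the absolute configuration of the two bridgeheads relative to C7, is the real difficulty.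
- Fragile groups: three prenyl alkenes (acid gives cyclic ethers and cation chemistry; no hydrogenation possible), the catechol (air oxidation as catecholate), and the chelating β-triketone (retro-Claisen, tautomers).
- Without the C6–C7–C8 bridge, the six carbons C1, C2, C3, C4, C5, C9 form a mirror-symmetric phloroglucinol-type ring: C1 is equivalent to C5 and C2 to C4 about the C3···C9 axis.
- The key step exploits this latent symmetry and the C7–C8 bond of the bridge. C7–C8 maps onto an epoxidized prenyl group on C5, whose tertiary carbon C8 is attacked by C1, as in the presumed biosynthesis.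
- In the biosynthesis a prenyl cation adds to C7; here a temporary oxygen takes that place. It controls the ring closure, locks C7 and C9 in a temporary ketal ring, and is exchanged for carbon afterwards.

## Logic of the disconnections

**24 to 23.** The O–Si bonds of the catechol and the O–CH3 bond at C4 are cut. The free catechol and the free β-triketone would chelate metals and interfere with every organometallic step, so they are unmasked last. The forward step must free three oxygens without acid (prenyl groups) and without oxidizing the catecholate.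

**23 to 17 and 21.** The C3–C(aroyl) bond is cut. This removes the whole aryl ketone and leaves a vinylogous methyl ester whose C3–H can be lithiated. The demand is a regioselective deprotonation at C3 and an acylating agent whose phenol protection survives a lithium amide.

**17 to 16 to 14.** The two C=C bonds of the C5 and C7 prenyl groups are cut back to allyl groups (cross-metathesis), then the C1–CH2 bond of the bridgehead prenyl group is cut. Allyl groups are inert as nucleophiles and to the oxidant in the earlier steps. Removing the C1 substituent turns the C1–C8 problem into a bond between a tertiary and a quaternary carbon. The demand is a bridgehead carbanion at C1, which needs the C2 carbonyl next to C1–H and therefore the C4 (not C2) enol ether.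

**14 to 13 to 12.** The C7–C(allyl) bond is exchanged for a C7–O bond. C7 then carries a heteroatom that can come from an epoxide, and the C7 configuration of the target is made late, under control of the bicycle. The demand is a radical allylation that enters from the exo face.

**12 to 11 to 10.** The C9 carbonyl and the C7 hydroxyl are tied back into the C7–O–C9 ketal, and the C2 carbonyl is taken back to a CH2 group. This gives the direct product of the ring closure. The demands are an allylic oxidation that picks C2–H2 and a ketal hydrolysis that spares the vinylogous ester.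

**10 to 8 (key).** The C1–C8 bond and the O–C9 bond are cut. Ring B and the ketal ring open, C1, C5 and C9 stop being stereocentres, and a 6,6-dialkyl bis(enol ether) with a single epoxide stereocentre remains. The forward step must open the epoxide at its tertiary carbon with only one of two diastereotopic enol ethers.

**8 to 6 and 3, 6 to 4.** The two bonds from the quaternary ring carbon (the future C5) to the epoxide arm (C5–C6) and to the allyl group are cut. Both are alkylations of the same doubly activated ring carbon of a commercial diene. The epoxide-bearing electrophile goes in second, so the epoxide never meets the alkyllithium base.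

**3 to 2 to 1.** The C–Br bond and the epoxide C–O bonds are cut. The only externally introduced chirality of the route comes from one catalytic asymmetric epoxidation of a commodity allylic alcohol.

**21 to 20 to 18.** The acyl C–Cl and the O–Si bonds are cut back to the commercial dihydroxy acid.

## Other disconnections considered

**Alternative 1:** (the first that comes to mind). Cut C1–C2 and C4–C5, ring A, in the Effenberger manner. Forward: double C-acylation of the cyclohexanone enol ether A1 with malonyl dichloride A2 to the bicyclic trione A3, then the same bridgehead and C3 chemistry as here.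
- Ring B with its C7 stereocentre would have to be made enantioselectively in a separate sequence of several steps before the key step.
- The second acylation has to occur at a methylene next to the quaternary C8, where O-acylation and self-condensation of A2 should compete.
- It leaves exactly the same endgame, so nothing is saved after the key step.
- The chosen closure builds ring B and both bridgeheads in one step from an achiral ring and one catalytic epoxidation.

**Alternative 2:** Cut C1–C8 and C5–C6 from the aromatic, achiral acylphloroglucinol A4. Forward: dearomative annulation with the enal A5 (conjugate addition at the dimethylated carbon, loss of acetate, second conjugate addition) to the C7 aldehyde A6.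
- The two prenylated ring carbons of A4 are homotopic and equally nucleophilic. Absolute configuration could only come from an ion-paired chiral cation in a step that makes a quaternary–quaternary bond, with no covalent control element.
- The formyl group of A6 needs about four further operations to become a prenyl group.
- The chosen plan uses covalent substrate control from a stereocentre in the chain.

**Alternative 3:** The same C1–C8 cut, with carbon on C7 from the start. Forward: protonation of the isopropenyl group of dienone A7 (chain from an auxiliary-controlled alkylation) to the tertiary cation A8, attack by one diastereotopic vinylogous ester carbon, and direct formation of 14.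
- It is shorter on paper: no oxygen-to-carbon exchange at C7 and no late oxidation.
- In A8 the cationic carbon sits next to C7–H, the only stereocentre. Loss of that proton to the tetrasubstituted alkene, or a 1,2-hydride shift between the two tertiary positions, would scramble C7 before ring closure. With an achiral ring this is racemization of the whole skeleton.
- An acid strong enough to protonate a 1,1-disubstituted alkene also protonates the basic cross-conjugated dienone oxygen and switches off the nucleophile.
- The epoxide version forms the bond by backside displacement on a bridged electrophile and keeps the controlling stereocentre on an oxygen-bearing carbon that cannot be lost this way.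

Key step: step 5

Remark on the chemistry: the target is treated as one compound with its enol tautomers (drawn as the C4 enol); locants C1–C9 of the bicyclo[3.3.1]nonane are used for all bicyclic compounds, and allyl groups stand for the C5 and C7 prenyl groups until step 11.

## Steps

Step 1
Reactants: 1 3-methylbut-2-en-1-ol
Product: 2 [(2R)-3,3-dimethyloxiran-2-yl]methanol
Conditions: Ti(Oi-Pr)4 (10 mol %), D-(−)-diethyl tartrate (12 mol %), t-BuOOH (anhydrous), 4 Å MS, CH2Cl2, −20 °C; non-aqueous work-up
Reagents that add atoms: tert-butyl hydroperoxide, CC(C)(C)OO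
Why: Sharpless asymmetric epoxidation of a primary allylic alcohol; by the facial rule of this reaction the D-(−)-tartrate catalyst should give the (2R)-epoxy alcohol (the L-(+)-ester gives the 2S series), and this is the only step of the route in which chirality is introduced from outside.

Step 2
Reactants: 2 [(2R)-3,3-dimethyloxiran-2-yl]methanol
Product: 3 (2S)-2-(bromomethyl)-3,3-dimethyloxirane
Conditions: PPh3, CBr4, CH2Cl2, 0 °C
Reagents that add atoms: carbon tetrabromide, BrC(Br)(Br)Br
Why: Appel reaction at the primary carbon of a 2,3-epoxy alcohol; no bond to the stereocentre is touched, and the descriptor changes from R to S only because CH2Br outranks the ring carbon.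

Step 3
Reactants: 4 1,5-dimethoxycyclohexa-1,4-diene
Product: 6 1,5-dimethoxy-6-(prop-2-en-1-yl)cyclohexa-1,4-diene, via lithiated diene 5 (not isolated)
Conditions: t-BuLi (1.0 equiv), THF, −78 °C; allyl bromide, −78 to 0 °C
Reagents that add atoms: allyl bromide, C=CCBr
Why: Deprotonation at C6, the carbon flanked by both methoxy-bearing carbons (cyclohexadienyl anion with the alkoxy groups on its nodal positions), and C-alkylation at the same carbon, as in Birch reductive alkylations.

Step 4
Reactants: 6 1,5-dimethoxy-6-(prop-2-en-1-yl)cyclohexa-1,4-diene; 3 (2S)-2-(bromomethyl)-3,3-dimethyloxirane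
Product: 8 6-{[(2R)-3,3-dimethyloxiran-2-yl]methyl}-1,5-dimethoxy-6-(prop-2-en-1-yl)cyclohexa-1,4-diene, via lithiated allyl diene 7 (not isolated)
Conditions: t-BuLi (1.0 equiv), THF, −78 to −30 °C; then 3, −78 to 0 °C
Reagents that add atoms: none
Why: Second deprotonation at the same, now tertiary, doubly activated C6–H and SN2 displacement of the primary bromide by the soft cyclohexadienyl anion; the epoxide is added only after the alkyllithium is consumed, and the new quaternary carbon lies on the mirror plane of the ring, so the epoxide carbon stays the only stereocentre.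

Step 5
Reactants: 8 6-{[(2R)-3,3-dimethyloxiran-2-yl]methyl}-1,5-dimethoxy-6-(prop-2-en-1-yl)cyclohexa-1,4-diene
Product: 10 (1S,5S,7R,9R)-4,9-dimethoxy-8,8-dimethyl-5-(prop-2-en-1-yl)-7,9-epoxybicyclo[3.3.1]non-3-ene (oxygen bridge from C7 to C9), via oxocarbenium ion 9 (not isolated)
Conditions: Me3SiOTf (0.3 equiv), 2,6-lutidine (0.5 equiv), CH2Cl2, −78 °C
Reagents that add atoms: none
Why: Me3Si+ binds the epoxide oxygen of 8 and one methyl enol ether attacks the tertiary epoxide carbon C8 from the back, which forms the C1–C8 bond and oxocarbenium ion 9; the C7 silyl ether oxygen then adds to C9 and releases Me3Si+, so the silyl triflate turns over while 2,6-lutidine keeps the medium aprotic. The closest known reaction type is the Lewis-acid epoxide-opening cation–olefin cyclization onto an enol ether of a 6,6-dialkyl-1,5-dimethoxycyclohexa-1,4-diene, and it copies the biosynthetic C1-to-C8 closure with the epoxide oxygen in the place of the prenyl cation that Nature adds to C7. Ring B closes 6-endo-trig at the enol ether and in the endo mode at the epoxide (attack at the distal, tertiary carbon, favoured by its substitution and by the 5-endo-trig nature of the alternative at C7), and the oxolane ring O–C7–C8–C1–C9 closes 5-exo-trig at the oxocarbenium carbon. C7 keeps the epoxide configuration because no bond to it is broken. Backside attack holds the C7–O bond anti to the forming C1–C8 bond, that is equatorial on a chair-like ring B, and with the (2R)-epoxide only one of the two diastereotopic enol ethers reaches C8 through this chair while the other needs a boat, which sets C1 (S) and C5 (S) together. C9 (R) follows from geometry, since the oxygen bridge can only span the exo face of ring B. The step needs the enol ether to win over the monosubstituted allyl alkene as nucleophile (secured by its far higher nucleophilicity), C–C bond formation to win over a 1,2-hydride shift (secured by the pre-organized six-ring closure at −78 °C on a bridged, non-carbocationic electrophile), and one enol ether to win over the other (chair against boat); a minor boat product cannot close the ketal and is removed as a different compound, so it should not lower the enantiopurity of 10.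

Step 6
Reactants: 10 (1S,5S,7R,9R)-4,9-dimethoxy-8,8-dimethyl-5-(prop-2-en-1-yl)-7,9-epoxybicyclo[3.3.1]non-3-ene
Product: 11 (1R,5S,7R,9R)-4,9-dimethoxy-8,8-dimethyl-5-(prop-2-en-1-yl)-7,9-epoxybicyclo[3.3.1]non-3-en-2-one
Conditions: Pd(OH)2/C (5 mol %), t-BuOOH (5 equiv), K2CO3 (0.25 equiv), CH2Cl2, 4 °C
Reagents that add atoms: tert-butyl hydroperoxide, CC(C)(C)OO
Why: Allylic oxidation by tert-butylperoxyl radicals; C2–H2 is the only C–H allylic to the electron-rich enol ether, the allyl radical is oxygenated at its unhindered terminus C2 and not at C4 next to the quaternary C5, and the carbonate buffer protects enol ether and ketal (the C1 descriptor changes by priority only).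

Step 7
Reactants: 11 (1R,5S,7R,9R)-4,9-dimethoxy-8,8-dimethyl-5-(prop-2-en-1-yl)-7,9-epoxybicyclo[3.3.1]non-3-en-2-one
Product: 12 (1R,5S,7R)-7-hydroxy-4-methoxy-8,8-dimethyl-5-(prop-2-en-1-yl)bicyclo[3.3.1]non-3-ene-2,9-dione
Conditions: 1 M HCl, THF, 23 °C
Reagents that add atoms: water, O
Why: Acid hydrolysis of the mixed ketal through opening of the oxygen bridge to the methyloxocarbenium ion and addition of water; the vinylogous methyl ester should be much slower because its hydrolysis needs conjugate addition at C4 next to the quaternary C5, and no stereocentre is touched.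

Step 8
Reactants: 12 (1R,5S,7R)-7-hydroxy-4-methoxy-8,8-dimethyl-5-(prop-2-en-1-yl)bicyclo[3.3.1]non-3-ene-2,9-dione
Product: 13 O-[(1R,5S,7R)-4-methoxy-8,8-dimethyl-2,9-dioxo-5-(prop-2-en-1-yl)bicyclo[3.3.1]non-3-en-7-yl] O-phenyl carbonothioate
Conditions: PhOC(S)Cl, pyridine, DMAP (cat.), CH2Cl2, 23 °C
Reagents that add atoms: O-phenyl chlorothionoformate, S=C(Cl)Oc1ccccc1
Why: Thionoacylation of the secondary alcohol (the activation used for Barton–McCombie chemistry); the open hydroxy ketone form is trapped irreversibly even if it equilibrates with a bridged hemiketal.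

Step 9
Reactants: 13 O-[(1R,5S,7R)-4-methoxy-8,8-dimethyl-2,9-dioxo-5-(prop-2-en-1-yl)bicyclo[3.3.1]non-3-en-7-yl] O-phenyl carbonothioate
Product: 14 (1R,5S,7R)-4-methoxy-8,8-dimethyl-5,7-di(prop-2-en-1-yl)bicyclo[3.3.1]non-3-ene-2,9-dione
Conditions: allylSnBu3 (10 equiv), AIBN (0.2 equiv), PhH, 80 °C
Reagents that add atoms: allyltributylstannane, C=CC[Sn](CCCC)(CCCC)CCCC
Why: Keck radical allylation of a secondary thionocarbonate; the planar C7 radical erases the old configuration and the stannane should enter from the exo face because the endo lobe points into ring A (toward C3), which places the allyl group equatorial (7R), while 5-exo cyclization onto the C5 allyl group would need an impossible bridge between two equatorial positions.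

Step 10
Reactants: 14 (1R,5S,7R)-4-methoxy-8,8-dimethyl-5,7-di(prop-2-en-1-yl)bicyclo[3.3.1]non-3-ene-2,9-dione
Product: 16 (1R,5S,7R)-4-methoxy-8,8-dimethyl-1-(3-methylbut-2-en-1-yl)-5,7-di(prop-2-en-1-yl)bicyclo[3.3.1]non-3-ene-2,9-dione, via bridgehead lithium compound 15 (not isolated)
Conditions: LDA (LiN(i-Pr)2), THF, −78 °C; prenyl bromide, −78 to −30 °C
Reagents that add atoms: prenyl bromide, CC(C)=CCBr
Why: Bridgehead deprotonation of C1–H, which is flanked by the C2 and C9 carbonyl groups (a non-enolizable, inductively stabilized carbanion, a known reaction of O-methylated bicyclo[3.3.1]nonane-2,4,9-triones), and SN2 alkylation; the bicycle fixes the configuration at C1, and this makes the C1–C8 bond one between two quaternary carbons.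

Step 11
Reactants: 16 (1R,5S,7R)-4-methoxy-8,8-dimethyl-1-(3-methylbut-2-en-1-yl)-5,7-di(prop-2-en-1-yl)bicyclo[3.3.1]non-3-ene-2,9-dione
Product: 17 (1R,5S,7R)-4-methoxy-8,8-dimethyl-1,5,7-tris(3-methylbut-2-en-1-yl)bicyclo[3.3.1]non-3-ene-2,9-dione
Conditions: second-generation Grubbs catalyst RuCl2(=CHPh)(PCy3)(H2IMes) (10 mol %), 2-methylbut-2-ene/CH2Cl2, 40 °C
Reagents that add atoms: 2-methylbut-2-ene, CC=C(C)C
Why: Olefin cross-metathesis of the two monosubstituted allyl groups with excess trisubstituted alkene; the existing prenyl group only exchanges degenerately, and ring-closing metathesis between allyl groups on equatorial 1,3-positions is geometrically excluded.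

Step 12
Reactants: 18 3,4-dihydroxybenzoic acid
Product: 20 3,4-bis(tert-butyldimethylsilyloxy)benzoic acid, via silyl ester 19 (not isolated)
Conditions: TBSCl (3.3 equiv), imidazole, DMF, 23 °C; then AcOH/THF/H2O, 23 °C
Reagents that add atoms: tert-butyl(chloro)dimethylsilane, CC(C)(C)[Si](C)(C)Cl
Why: Exhaustive silylation followed by selective hydrolysis of the labile silyl ester, while the aryl silyl ethers survive dilute acetic acid.

Step 13
Reactants: 20 3,4-bis(tert-butyldimethylsilyloxy)benzoic acid
Product: 21 3,4-bis(tert-butyldimethylsilyloxy)benzoyl chloride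
Conditions: 1-chloro-N,N,2-trimethylprop-1-en-1-amine, CH2Cl2, 0 to 23 °C; used crude
Reagents that add atoms: 1-chloro-N,N,2-trimethylprop-1-en-1-amine (Ghosez reagent), CC(C)=C(Cl)N(C)C
Why: Acid chloride formation under neutral conditions with the Ghosez reagent; no HCl is set free, so the aryl silyl ethers survive.

Step 14
Reactants: 17 (1R,5S,7R)-4-methoxy-8,8-dimethyl-1,5,7-tris(3-methylbut-2-en-1-yl)bicyclo[3.3.1]non-3-ene-2,9-dione; 21 3,4-bis(tert-butyldimethylsilyloxy)benzoyl chloride
Product: 23 (1S,5S,7R)-3-[3,4-bis(tert-butyldimethylsilyloxy)benzoyl]-4-methoxy-8,8-dimethyl-1,5,7-tris(3-methylbut-2-en-1-yl)bicyclo[3.3.1]non-3-ene-2,9-dione, via C3-lithio compound 22 (not isolated)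
Conditions: LiTMP (lithium 2,2,6,6-tetramethylpiperidide), THF, −78 °C; then 21, −78 to −20 °C
Reagents that add atoms: none
Why: α-Lithiation of the vinylogous ester at the vinylic C3–H (between the C2 carbonyl and the C4 methoxy group) by a hindered amide base, then acylation with the acid chloride, a known sequence on this class of O-methylated triones; both bridgeheads are blocked and the silyl ethers are inert (the C1 descriptor changes by priority only).

Step 15
Reactants: 23 (1S,5S,7R)-3-[3,4-bis(tert-butyldimethylsilyloxy)benzoyl]-4-methoxy-8,8-dimethyl-1,5,7-tris(3-methylbut-2-en-1-yl)bicyclo[3.3.1]non-3-ene-2,9-dione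
Product: 24 aristophenone A, (1S,5S,7R)-3-(3,4-dihydroxybenzoyl)-4-hydroxy-8,8-dimethyl-1,5,7-tris(3-methylbut-2-en-1-yl)bicyclo[3.3.1]non-3-ene-2,9-dione
Conditions: LiOH, 1,4-dioxane/H2O (degassed, argon), 90 °C; then 1 M HCl to pH 3, 0 °C
Reagents that add atoms: lithium hydroxide, [Li+].[OH-]
Why: Hydroxide adds to C4 of the doubly activated vinylogous ester and expels methoxide (addition–elimination), and it cleaves the aryl silyl ethers at silicon; no stereocentre is α to an enolizable position, so none can epimerize, and cold acidification should give the enolized triketone without touching the prenyl groups.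

## Compound list

1 | 3-methylbut-2-en-1-ol | CC(C)=CCO | starting material
2 | [(2R)-3,3-dimethyloxiran-2-yl]methanol | OC[C@H]1OC1(C)C | intermediate
3 | (2S)-2-(bromomethyl)-3,3-dimethyloxirane | BrC[C@H]1OC1(C)C | intermediate
4 | 1,5-dimethoxycyclohexa-1,4-diene | COC1=CCC=C(OC)C1 | starting material
5 | 6-lithio-1,5-dimethoxycyclohexa-1,4-diene | [Li]C1C(OC)=CCC=C1OC | intermediate (not isolated)
6 | 1,5-dimethoxy-6-(prop-2-en-1-yl)cyclohexa-1,4-diene | C=CCC1C(OC)=CCC=C1OC | intermediate
7 | 6-lithio-1,5-dimethoxy-6-(prop-2-en-1-yl)cyclohexa-1,4-diene | [Li]C1(CC=C)C(OC)=CCC=C1OC | intermediate (not isolated)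
8 | 6-{[(2R)-3,3-dimethyloxiran-2-yl]methyl}-1,5-dimethoxy-6-(prop-2-en-1-yl)cyclohexa-1,4-diene | C=CCC1(C[C@H]2OC2(C)C)C(OC)=CCC=C1OC | intermediate
9 | [(1S,5S,7R)-4-methoxy-8,8-dimethyl-5-(prop-2-en-1-yl)-7-(trimethylsilyloxy)bicyclo[3.3.1]non-3-en-9-ylidene](methyl)oxonium | C[Si](C)(C)O[C@@H]1C[C@]2(CC=C)C(=[O+]C)[C@@H](CC=C2OC)C1(C)C | intermediate (not isolated)
10 | (1S,5S,7R,9R)-4,9-dimethoxy-8,8-dimethyl-5-(prop-2-en-1-yl)-7,9-epoxybicyclo[3.3.1]non-3-ene | O3[C@@H]1C[C@]2(CC=C)[C@@]3(OC)[C@@H](CC=C2OC)C1(C)C | intermediate
11 | (1R,5S,7R,9R)-4,9-dimethoxy-8,8-dimethyl-5-(prop-2-en-1-yl)-7,9-epoxybicyclo[3.3.1]non-3-en-2-one | O3[C@@H]1C[C@]2(CC=C)[C@@]3(OC)[C@@H](C(=O)C=C2OC)C1(C)C | intermediate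
12 | (1R,5S,7R)-7-hydroxy-4-methoxy-8,8-dimethyl-5-(prop-2-en-1-yl)bicyclo[3.3.1]non-3-ene-2,9-dione | O[C@@H]1C[C@]2(CC=C)C(=O)[C@@H](C(=O)C=C2OC)C1(C)C | intermediate
13 | O-[(1R,5S,7R)-4-methoxy-8,8-dimethyl-2,9-dioxo-5-(prop-2-en-1-yl)bicyclo[3.3.1]non-3-en-7-yl] O-phenyl carbonothioate | S=C(Oc3ccccc3)O[C@@H]1C[C@]2(CC=C)C(=O)[C@@H](C(=O)C=C2OC)C1(C)C | intermediate
14 | (1R,5S,7R)-4-methoxy-8,8-dimethyl-5,7-di(prop-2-en-1-yl)bicyclo[3.3.1]non-3-ene-2,9-dione | C=CC[C@@H]1C[C@]2(CC=C)C(=O)[C@@H](C(=O)C=C2OC)C1(C)C | intermediate
15 | 1-lithio derivative of 14 (lithium in the place of the bridgehead hydrogen at C1) | C=CC[C@@H]1C[C@]2(CC=C)C(=O)[C@@]([Li])(C(=O)C=C2OC)C1(C)C | intermediate (not isolated)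
16 | (1R,5S,7R)-4-methoxy-8,8-dimethyl-1-(3-methylbut-2-en-1-yl)-5,7-di(prop-2-en-1-yl)bicyclo[3.3.1]non-3-ene-2,9-dione | C=CC[C@@H]1C[C@]2(CC=C)C(=O)[C@@](CC=C(C)C)(C(=O)C=C2OC)C1(C)C | intermediate
17 | (1R,5S,7R)-4-methoxy-8,8-dimethyl-1,5,7-tris(3-methylbut-2-en-1-yl)bicyclo[3.3.1]non-3-ene-2,9-dione | CC(C)=CC[C@@H]1C[C@]2(CC=C(C)C)C(=O)[C@@](CC=C(C)C)(C(=O)C=C2OC)C1(C)C | intermediate
18 | 3,4-dihydroxybenzoic acid | O=C(O)c1ccc(O)c(O)c1 | starting material
19 | tert-butyldimethylsilyl 3,4-bis(tert-butyldimethylsilyloxy)benzoate | CC(C)(C)[Si](C)(C)OC(=O)c1ccc(O[Si](C)(C)C(C)(C)C)c(O[Si](C)(C)C(C)(C)C)c1 | intermediate (not isolated)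
20 | 3,4-bis(tert-butyldimethylsilyloxy)benzoic acid | O=C(O)c1ccc(O[Si](C)(C)C(C)(C)C)c(O[Si](C)(C)C(C)(C)C)c1 | intermediate
21 | 3,4-bis(tert-butyldimethylsilyloxy)benzoyl chloride | O=C(Cl)c1ccc(O[Si](C)(C)C(C)(C)C)c(O[Si](C)(C)C(C)(C)C)c1 | intermediate
22 | 3-lithio derivative of 17 (lithium on the vinylic C3) | CC(C)=CC[C@@H]1C[C@]2(CC=C(C)C)C(=O)[C@@](CC=C(C)C)(C(=O)C([Li])=C2OC)C1(C)C | intermediate (not isolated)
23 | (1S,5S,7R)-3-[3,4-bis(tert-butyldimethylsilyloxy)benzoyl]-4-methoxy-8,8-dimethyl-1,5,7-tris(3-methylbut-2-en-1-yl)bicyclo[3.3.1]non-3-ene-2,9-dione | CC(C)=CC[C@@H]1C[C@]2(CC=C(C)C)C(=O)[C@@](CC=C(C)C)(C(=O)C(C(=O)c3ccc(O[Si](C)(C)C(C)(C)C)c(O[Si](C)(C)C(C)(C)C)c3)=C2OC)C1(C)C | intermediate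
24 | aristophenone A, (1S,5S,7R)-3-(3,4-dihydroxybenzoyl)-4-hydroxy-8,8-dimethyl-1,5,7-tris(3-methylbut-2-en-1-yl)bicyclo[3.3.1]non-3-ene-2,9-dione | CC(C)=CC[C@@H]1C[C@]2(CC=C(C)C)C(=O)[C@@](CC=C(C)C)(C(=O)C(C(=O)c3ccc(O)c(O)c3)=C2O)C1(C)C | target

## Step count and least certain steps

Total step count: 15. Longest linear sequence: 12 steps (steps 1, 2, 4 to 11, 14, 15).

**Step 5 (key step).**
- What may go wrong: the silyl triflate may consume the two acid-labile enol ethers (silyl transfer, hydrolysis on traces of water) faster than it opens the hindered trisubstituted epoxide. The activated epoxide may also rearrange by a 1,2-hydride shift (Meinwald rearrangement) before the C–C bond forms. Closure through the other enol ether (boat) would cost yield only, because that diastereomer cannot close the ketal.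
- Fallback: it sets out from 8 and comes back to the route at 11. The doubly allylic ring CH2 of 8 is oxidized first (Pd(OH)2/C, t-BuOOH, K2CO3, CH2Cl2) to the cross-conjugated dienone 4-{[(2R)-3,3-dimethyloxiran-2-yl]methyl}-3,5-dimethoxy-4-(prop-2-en-1-yl)cyclohexa-2,5-dien-1-one F1. Its ring is an acid-stable bis(vinylogous ester). A Brønsted acid (camphorsulfonic acid, CH2Cl2, 0 °C) then opens the epoxide with the α-carbon of one vinylogous ester through the same chair, and the C7 hydroxyl captures the methyloxocarbenium carbon. This gives 11 directly and makes step 6 unnecessary. The fallback changes the nucleophile, the mode of activation and the order of oxidation and ring closure.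

**Step 10 (bridgehead prenylation).**
- What may go wrong: C–C bond formation between the pyramidal bridgehead carbanion 15, which sits next to the quaternary C8, and the bulky allylic bromide may be slower than proton return or deprotonation at the vinylic C3–H.
- Fallback: it sets out from 14 and comes back at 17. The bridgehead anion is quenched with the small electrophile iodine (LDA, THF, −78 °C; I2) to give (1S,5S,7R)-1-iodo-4-methoxy-8,8-dimethyl-5,7-di(prop-2-en-1-yl)bicyclo[3.3.1]non-3-ene-2,9-dione F2. A bridgehead radical, which is insensitive to the crowding, is then allylated (allylSnBu3, AIBN, PhH, 80 °C) to (1R,5S,7R)-4-methoxy-8,8-dimethyl-1,5,7-tri(prop-2-en-1-yl)bicyclo[3.3.1]non-3-ene-2,9-dione F3. Cross-metathesis of all three allyl groups with 2-methylbut-2-ene under the conditions of step 11 gives 17.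

**Step 14 (C3 aroylation).**
- What may go wrong: the hindered vinyllithium 22 may be acylated only slowly, so that the amide base consumes 21 or conversion stops early.
- Fallback: it sets out from 17 (through 22) and comes back at 23. The vinyllithium is trapped with the more reactive aldehyde 3,4-bis(tert-butyldimethylsilyloxy)benzaldehyde F4 (from 3,4-dihydroxybenzaldehyde, TBSCl, imidazole, DMF). The resulting carbinol (1S,5S,7R)-3-{[3,4-bis(tert-butyldimethylsilyloxy)phenyl](hydroxy)methyl}-4-methoxy-8,8-dimethyl-1,5,7-tris(3-methylbut-2-en-1-yl)bicyclo[3.3.1]non-3-ene-2,9-dione F5 (both carbinol epimers) is oxidized with Dess–Martin periodinane (CH2Cl2, 23 °C) to 23.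

**Step 15 (global deprotection).**
- What may go wrong: the catecholate may be oxidized by traces of oxygen in hot hydroxide, and the β-triketone may lose the aroyl group by retro-Claisen cleavage.
- Fallback: it sets out from 23 and comes back at 24. The silyl ethers are removed first with Bu4NF/AcOH (THF, 0 °C) to (1S,5S,7R)-3-(3,4-dihydroxybenzoyl)-4-methoxy-8,8-dimethyl-1,5,7-tris(3-methylbut-2-en-1-yl)bicyclo[3.3.1]non-3-ene-2,9-dione F6. The methyl group is then removed by SN2 attack of chloride (LiCl, DMSO, 120 °C, argon), a non-hydrolytic demethylation, and mild acidification gives 24.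

## Further compounds

F1 | step 5 | 4-{[(2R)-3,3-dimethyloxiran-2-yl]methyl}-3,5-dimethoxy-4-(prop-2-en-1-yl)cyclohexa-2,5-dien-1-one | C=CCC1(C[C@H]2OC2(C)C)C(OC)=CC(=O)C=C1OC
F2 | step 10 | (1S,5S,7R)-1-iodo-4-methoxy-8,8-dimethyl-5,7-di(prop-2-en-1-yl)bicyclo[3.3.1]non-3-ene-2,9-dione | C=CC[C@@H]1C[C@]2(CC=C)C(=O)[C@@](I)(C(=O)C=C2OC)C1(C)C
F3 | step 10 | (1R,5S,7R)-4-methoxy-8,8-dimethyl-1,5,7-tri(prop-2-en-1-yl)bicyclo[3.3.1]non-3-ene-2,9-dione | C=CC[C@@H]1C[C@]2(CC=C)C(=O)[C@@](CC=C)(C(=O)C=C2OC)C1(C)C
F4 | step 14 | 3,4-bis(tert-butyldimethylsilyloxy)benzaldehyde | O=Cc1ccc(O[Si](C)(C)C(C)(C)C)c(O[Si](C)(C)C(C)(C)C)c1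
F5 | step 14 | (1S,5S,7R)-3-{[3,4-bis(tert-butyldimethylsilyloxy)phenyl](hydroxy)methyl}-4-methoxy-8,8-dimethyl-1,5,7-tris(3-methylbut-2-en-1-yl)bicyclo[3.3.1]non-3-ene-2,9-dione, both carbinol epimers | CC(C)=CC[C@@H]1C[C@]2(CC=C(C)C)C(=O)[C@@](CC=C(C)C)(C(=O)C(C(O)c3ccc(O[Si](C)(C)C(C)(C)C)c(O[Si](C)(C)C(C)(C)C)c3)=C2OC)C1(C)C
F6 | step 15 | (1S,5S,7R)-3-(3,4-dihydroxybenzoyl)-4-methoxy-8,8-dimethyl-1,5,7-tris(3-methylbut-2-en-1-yl)bicyclo[3.3.1]non-3-ene-2,9-dione | CC(C)=CC[C@@H]1C[C@]2(CC=C(C)C)C(=O)[C@@](CC=C(C)C)(C(=O)C(C(=O)c3ccc(O)c(O)c3)=C2OC)C1(C)C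
A1 | alternative 1 | (4R)-1-methoxy-5,5-dimethyl-2,4-bis(3-methylbut-2-en-1-yl)cyclohex-1-ene | COC1=C(CC=C(C)C)C[C@@H](CC=C(C)C)C(C)(C)C1
A2 | alternative 1 | malonyl dichloride | O=C(Cl)CC(Cl)=O
A3 | alternative 1 | (1R,5S,7R)-4-hydroxy-8,8-dimethyl-5,7-bis(3-methylbut-2-en-1-yl)bicyclo[3.3.1]non-3-ene-2,9-dione | CC(C)=CC[C@@H]1C[C@]2(CC=C(C)C)C(=O)[C@@H](C(=O)C=C2O)C1(C)C
A4 | alternative 2 | [3,4-bis(tert-butyldimethylsilyloxy)phenyl][2,4,6-trihydroxy-3,5-bis(3-methylbut-2-en-1-yl)phenyl]methanone | CC(C)=CCc1c(O)c(CC=C(C)C)c(O)c(C(=O)c2ccc(O[Si](C)(C)C(C)(C)C)c(O[Si](C)(C)C(C)(C)C)c2)c1O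
A5 | alternative 2 | (2-formyl-3-methylbut-2-en-1-yl) acetate | CC(=O)OCC(C=O)=C(C)C
A6 | alternative 2 | (1S,5S,7R)-3-[3,4-bis(tert-butyldimethylsilyloxy)benzoyl]-4-hydroxy-8,8-dimethyl-1,5-bis(3-methylbut-2-en-1-yl)-2,9-dioxobicyclo[3.3.1]non-3-ene-7-carbaldehyde | O=C[C@@H]1C[C@]2(CC=C(C)C)C(=O)[C@@](CC=C(C)C)(C(=O)C(C(=O)c3ccc(O[Si](C)(C)C(C)(C)C)c(O[Si](C)(C)C(C)(C)C)c3)=C2O)C1(C)C
A7 | alternative 3 | 3,5-dimethoxy-4-(prop-2-en-1-yl)-4-[(2R)-2-(prop-1-en-2-yl)pent-4-en-1-yl]cyclohexa-2,5-dien-1-one | C=CC[C@@H](C(C)=C)CC1(CC=C)C(OC)=CC(=O)C=C1OC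
A8 | alternative 3 | (3R)-3-{[2,6-dimethoxy-4-oxo-1-(prop-2-en-1-yl)cyclohexa-2,5-dien-1-yl]methyl}-2-methylhex-5-en-2-ylium | C=CC[C@@H]([C+](C)C)CC1(CC=C)C(OC)=CC(=O)C=C1OC
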